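**Retrosynthetic overview**
1. The last step is LiAlH4 reduction of the two C18 methyl esters; the whole route runs in the ester series.
2. The central cyclohexene is formed last by cutting its own C13=C14 double bond back to a 1,6-keto-aldehyde, closed forward by intramolecular reductive carbonyl coupling (a titanium ketyl makes the aldehyde carbon a nucleophile toward the ketone carbon).
3. The keto-aldehyde comes from an anti-configured aldehyde by Me addition/oxidation and CO/H2 on a vinyl group; its C12–C14′ bond and both new stereocentres come from one Ir/amine dual-catalytic allylation of a C13 aldehyde with a dienyl carbinol.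
4. Both coupling partners derive from one C12 aldehyde (Wittig plus vinyl Grignard; one-carbon homologation).
5. The C12 aldehyde comes from methyl abietate by cleavage of ring C; the two decalins (rings A and B of each half, with C4, C5, C9, C10) are never built, they come from the chiral pool.

**Definitions and assumptions**
- Lab = (1S,4aR,5R,8aR)-5-(methoxycarbonyl)-5,8a-dimethyl-2-methylidenedecahydronaphthalen-1-yl, i.e. the labd-8(17)-ene bicycle (4R,5R,9S,10R; α-CO2Me and β-CH3 at C4) attached through C9. LabOH is the same unit with CH2OH in place of CO2Me.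
- Locants follow the labdane skeleton of each half: unprimed for the half that supplies ring carbon C12, primed for the half that supplies C14′.
- Assumption: methyl abietate is bought as such (technical grade, purified by chromatography).
- The enantiomer of the phosphoramidite–olefin ligand that gives (S) at C14′ is used in step 8; the two catalysts act independently.

**Route**

Step 1
Reactants: 1 methyl abietate
Product: 3 methyl 13,14-dioxo-13,14-secoabiet-7-en-18-oate (keto-enal), via ozonide 2 (not isolated)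
Conditions: O3 (1.0 equiv), CH2Cl2, −78 °C; then Me2S, −78 °C to rt
Reagents that add atoms: ozone, [O-][O+]=O
Why: Ozonolysis; the 13,14-alkene is the more electron-rich and less hindered end of the diene and the remaining 7,8-alkene becomes a deactivated enal after the first cleavage, so the reaction stops there with C4, C5, C9 and C10 untouched.

Step 2
Reactants: 3 keto-enal
Product: 5 2-methyl-5-Lab-pentan-3-one, via tosylhydrazone 4 (not isolated)
Conditions: TsNHNH2 (1.05 equiv), THF, 0 °C to rt; then catecholborane (1.2 equiv), CHCl3, 0 °C; then NaOAc·3H2O, 60 °C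
Reagents that add atoms: none
Why: Kabalka reductive alkene transposition; the aldehyde forms the hydrazone much faster than the hindered isopropyl ketone, hydride adds to C=N, and the allylic diazene loses N2 by retro-ene shift to give the exocyclic C8=C17 methylene with H delivered to C7 and no change at C9.

Step 3
Reactants: 5 2-methyl-5-Lab-pentan-3-one
Product: 6 4-hydroxy-2-methyl-5-Lab-pentan-3-one (C12 epimers)
Conditions: NaN(SiMe3)2 (1.1 equiv), THF, −78 °C; then 2-(phenylsulfonyl)-3-phenyloxaziridine (1.3 equiv), −78 °C; aq. NH4Cl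
Reagents that add atoms: 2-(phenylsulfonyl)-3-phenyloxaziridine, O=S(=O)(c1ccccc1)N1OC1c1ccccc1
Why: Davis enolate hydroxylation; kinetic deprotonation occurs at the CH2 (C12) and not at the isopropyl CH, and the new carbinol centre is cleaved in the next step.

Step 4
Reactants: 6 α-ketol
Product: 7 2-Lab-ethanal
Conditions: H5IO6 (1.5 equiv), THF/H2O, 0 °C to rt
Reagents that add atoms: none
Why: Malaprade-type periodate cleavage of the α-ketol C12–C13 bond gives the C12 aldehyde and isobutyric acid without touching the alkene or the hindered ester.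

Step 5
Reactants: 7 2-Lab-ethanal
Product: 8 (2E)-2-methyl-4-Lab-but-2-enal
Conditions: Ph3P=C(CH3)CHO (1.3 equiv), toluene, 90 °C
Reagents that add atoms: 2-(triphenylphosphoranylidene)propanal, CC(C=O)=P(c1ccccc1)(c1ccccc1)c1ccccc1
Why: Wittig olefination with a stabilised ylide gives the (E)-trisubstituted C12′=C13′ alkene of the target side chain (typically above 20:1).

Step 6
Reactants: 8 (E)-enal
Product: 9 (4E)-4-methyl-6-Lab-hexa-1,4-dien-3-ol (C14′ epimers)
Conditions: CH2=CHMgBr (1.2 equiv), THF, −78 °C; aq. NH4Cl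
Reagents that add atoms: vinylmagnesium bromide, C=C[Mg]Br
Why: Grignard 1,2-addition to an α-branched enal; the carbinol configuration is irrelevant because it is ionised in step 8.

Step 7
Reactants: 7 2-Lab-ethanal
Product: 11 3-Lab-propanal, via enol ether 10 (not isolated)
Conditions: Ph3P(CH2OCH3)Cl (1.5 equiv), KN(SiMe3)2 (1.4 equiv), THF, 0 °C; then 1 M aq. HCl (cat.), THF, 0 °C
Reagents that add atoms: (methoxymethyl)triphenylphosphonium chloride, COC[P+](c1ccccc1)(c1ccccc1)c1ccccc1.[Cl-]; water, O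
Why: Wittig one-carbon homologation followed by mild enol ether hydrolysis gives the C13 aldehyde whose α-carbon is C12.

Step 8
Reactants: 11 3-Lab-propanal (1.5 equiv); 9 dienyl carbinol
Product: 12 (2S,3S,4E)-3-ethenyl-4-methyl-6-Lab-2-(Lab-methyl)hex-4-enal
Conditions: [Ir(cod)Cl]2 (3 mol %), enantiopure phosphoramidite–olefin ligand from BINOL and 5H-dibenzo[b,f]azepine (12 mol %), (R)-diarylprolinol TMS ether with Ar = 3,5-(CF3)2C6H3 (15 mol %), (MeO)2P(O)OH (0.5 equiv), ClCH2CH2Cl, 25 °C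
Reagents that add atoms: none
Why: Stereodivergent Ir/amine dual-catalytic α-allylation of a linear aldehyde (Carreira type); the Ir-allyl from 9 is attacked at the branched carbon C14′ by the enamine of 11, the ligand sets C14′ (S) and the amine sets C12 (S), giving the 2,3-anti isomer that becomes the cis ring.

Step 9
Reactants: 12 anti-aldehyde
Product: 13 (3S,4S,5E)-4-ethenyl-5-methyl-7-Lab-3-(Lab-methyl)hept-5-en-2-ol (C2 epimers)
Conditions: MeMgBr (1.2 equiv), THF, −78 °C; aq. NH4Cl
Reagents that add atoms: methylmagnesium bromide, C[Mg]Br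
Why: Grignard 1,2-addition to the aldehyde is far faster than attack on the two neopentyl-type C18 esters, and the low temperature avoids epimerisation at C12.

Step 10
Reactants: 13 secondary alcohol
Product: 14 (3S,4S,5E)-4-ethenyl-5-methyl-7-Lab-3-(Lab-methyl)hept-5-en-2-one
Conditions: Dess–Martin periodinane (1.3 equiv), CH2Cl2, 0 °C to rt
Reagents that add atoms: none
Why: Dess–Martin oxidation is non-basic, so the α-stereocentre C12 of the new methyl ketone is not epimerised.

Step 11
Reactants: 14 methyl ketone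
Product: 15 (4S,5S)-5-acetyl-6-Lab-4-[(2E)-4-Lab-but-2-en-2-yl]hexanal
Conditions: Rh(acac)(CO)2 (1 mol %), BiPhePhos (2 mol %), CO/H2 (1:1, 10 bar), toluene, 60 °C
Reagents that add atoms: carbon monoxide, [C-]#[O+]
Why: Linear-selective hydroformylation; the monosubstituted vinyl group reacts much faster than the 1,1-disubstituted and trisubstituted alkenes and supplies the missing ring carbon C14 as an aldehyde.

Step 12
Reactants: 15 keto-aldehyde
Product: 16 (5S,6S)-1-methyl-6-(Lab-methyl)-5-[(2E)-4-Lab-but-2-en-2-yl]cyclohex-1-ene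
Conditions: TiCl3(DME)1.5 (8 equiv), Zn(Cu) (20 equiv), DME, reflux; 15 added over 30 h
Reagents that add atoms: none
Why: Intramolecular McMurry coupling; low-valent titanium reduces the aldehyde to a titanium ketyl, a carbonyl carbon with reversed (nucleophilic, acyl-anion-type) polarity that attacks the ketone carbon, so two normally electrophilic carbons are joined in a six-membered ring and the titanium pinacolate is deoxygenated to the C13=C14 alkene without creating or touching a stereocentre.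

Step 13
Reactants: 16 diester
Product: 17 (5S,6S)-1-methyl-6-(LabOH-methyl)-5-[(2E)-4-LabOH-but-2-en-2-yl]cyclohex-1-ene (target)
Conditions: LiAlH4 (3 equiv), THF, 0 °C to reflux
Reagents that add atoms: none
Why: Hydride reduction of both hindered methyl esters to the primary alcohols leaves all five alkenes and all stereocentres unchanged.

**Compound list**
1 | methyl abietate | CC(C)C1=CC2=CC[C@H]3[C@](C)(C(=O)OC)CCC[C@]3(C)[C@H]2CC1 | starting material
2 | 13,14-ozonide of methyl abietate (C13/C14 mixture) | CC(C)C15OC(OO5)C2=CC[C@H]3[C@](C)(C(=O)OC)CCC[C@]3(C)[C@H]2CC1 | intermediate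
3 | methyl 13,14-dioxo-13,14-secoabiet-7-en-18-oate | O=CC1=CC[C@H]2[C@](C)(C(=O)OC)CCC[C@]2(C)[C@H]1CCC(=O)C(C)C | intermediate
4 | tosylhydrazone of the aldehyde of 3 | Cc1ccc(cc1)S(=O)(=O)N/N=C/C1=CC[C@H]2[C@](C)(C(=O)OC)CCC[C@]2(C)[C@H]1CCC(=O)C(C)C | intermediate
5 | 2-methyl-5-Lab-pentan-3-one | C=C1CC[C@H]2[C@](C)(C(=O)OC)CCC[C@]2(C)[C@H]1CCC(=O)C(C)C | intermediate
6 | 4-hydroxy-2-methyl-5-Lab-pentan-3-one (C12 epimers) | C=C1CC[C@H]2[C@](C)(C(=O)OC)CCC[C@]2(C)[C@H]1CC(O)C(=O)C(C)C | intermediate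
7 | 2-Lab-ethanal | C=C1CC[C@H]2[C@](C)(C(=O)OC)CCC[C@]2(C)[C@H]1CC=O | intermediate
8 | (2E)-2-methyl-4-Lab-but-2-enal | C=C1CC[C@H]2[C@](C)(C(=O)OC)CCC[C@]2(C)[C@H]1C/C=C(\C)C=O | intermediate
9 | (4E)-4-methyl-6-Lab-hexa-1,4-dien-3-ol (C3 epimers) | C=C1CC[C@H]2[C@](C)(C(=O)OC)CCC[C@]2(C)[C@H]1C/C=C(\C)C(O)C=C | intermediate
10 | 1-methoxy-3-Lab-prop-1-ene (E/Z mixture) | C=C1CC[C@H]2[C@](C)(C(=O)OC)CCC[C@]2(C)[C@H]1CC=COC | intermediate
11 | 3-Lab-propanal | C=C1CC[C@H]2[C@](C)(C(=O)OC)CCC[C@]2(C)[C@H]1CCC=O | intermediate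
12 | (2S,3S,4E)-3-ethenyl-4-methyl-6-Lab-2-(Lab-methyl)hex-4-enal | C=C1CC[C@H]2[C@](C)(C(=O)OC)CCC[C@]2(C)[C@H]1C/C=C(\C)[C@@H](C=C)[C@@H](C=O)C[C@H]1C(=C)CC[C@H]2[C@](C)(C(=O)OC)CCC[C@]12C | intermediate
13 | (3S,4S,5E)-4-ethenyl-5-methyl-7-Lab-3-(Lab-methyl)hept-5-en-2-ol (C2 epimers) | C=C1CC[C@H]2[C@](C)(C(=O)OC)CCC[C@]2(C)[C@H]1C/C=C(\C)[C@@H](C=C)[C@@H](C(C)O)C[C@H]1C(=C)CC[C@H]2[C@](C)(C(=O)OC)CCC[C@]12C | intermediate
14 | (3S,4S,5E)-4-ethenyl-5-methyl-7-Lab-3-(Lab-methyl)hept-5-en-2-one | C=C1CC[C@H]2[C@](C)(C(=O)OC)CCC[C@]2(C)[C@H]1C/C=C(\C)[C@@H](C=C)[C@@H](C(C)=O)C[C@H]1C(=C)CC[C@H]2[C@](C)(C(=O)OC)CCC[C@]12C | intermediate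
15 | (4S,5S)-5-acetyl-6-Lab-4-[(2E)-4-Lab-but-2-en-2-yl]hexanal | C=C1CC[C@H]2[C@](C)(C(=O)OC)CCC[C@]2(C)[C@H]1C/C=C(\C)[C@@H](CCC=O)[C@@H](C(C)=O)C[C@H]1C(=C)CC[C@H]2[C@](C)(C(=O)OC)CCC[C@]12C | intermediate
16 | (5S,6S)-1-methyl-6-(Lab-methyl)-5-[(2E)-4-Lab-but-2-en-2-yl]cyclohex-1-ene | C=C1CC[C@H]2[C@](C)(C(=O)OC)CCC[C@]2(C)[C@H]1C/C=C(\C)[C@H]1CCC=C(C)[C@H]1C[C@H]1C(=C)CC[C@H]2[C@](C)(C(=O)OC)CCC[C@]12C | intermediate
17 | CNP0194625.1, the bis(hydroxymethyl) compound | C=C1CC[C@H]2[C@](C)(CO)CCC[C@]2(C)[C@H]1C/C=C(\C)[C@H]1CCC=C(C)[C@H]1C[C@H]1C(=C)CC[C@H]2[C@](C)(CO)CCC[C@]12C | target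

**Step count and risks**
Total: 13 steps from methyl abietate. Longest linear sequence: 12 steps (steps 1–6, then 8–13); the other branch (steps 1–4, 7) joins at step 8.

Most likely to fail, step 8: the dienyl carbinol is bulky, the pentadienyl–iridium could be attacked at the wrong terminus, and the catalyst pair may be mismatched with the substrates. The fallback sets out from 11 and 8 and returns at 14. Compound 11 is oxidised (NaClO2, NaH2PO4, 2-methyl-2-butene) to 3-Lab-propanoic acid F1. Compound 8 is extended with (EtO)2P(O)CH2CO2Et and NaH to the ethyl (2E,4E)-dienoate F2 and reduced with i-Bu2AlH at −78 °C to the linear dienol F3. DCC and DMAP join acid and alcohol as the allyl ester F4. An enantioselective boron-enolate Ireland–Claisen rearrangement (Corey's C2-symmetric diazaborolidine bromide, amine base chosen for the 2,3-anti series) then gives the γ,δ-unsaturated acid F5 with the same C12–C14′ bond and configuration. MeLi (2.2 equiv) converts the acid directly into methyl ketone 14.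

Most likely to fail, step 11: the hydroformylation may isomerise the skipped diene or touch the exocyclic methylenes. The fallback sets out from 14 and returns at 15. Selective hydroboration of the vinyl group with Cy2BH and oxidation with NaBO3 gives the primary keto alcohol F6. Dess–Martin oxidation gives the 1,5-keto-aldehyde F7. Aldehyde-selective Wittig reaction with Ph3P=CHOCH3 (1 equiv, −78 °C) gives the enol ether F8, and mild aqueous acid hydrolysis gives 15.

Most likely to fail, step 12: the McMurry coupling may epimerise C12 next to the ketone or attack the esters on long exposure. The fallback sets out from 15 and returns at 16. Non-basic double methylenation with Zn, CH2Br2 and TiCl4 gives the isopropenyl/butenyl diene F9. Ring-closing metathesis with the second-generation Grubbs catalyst then closes the same C13=C14 bond to give 16.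

**Further compounds**
F1 | step 8 | 3-Lab-propanoic acid | C=C1CC[C@H]2[C@](C)(C(=O)OC)CCC[C@]2(C)[C@H]1CCC(=O)O
F2 | step 8 | ethyl (2E,4E)-4-methyl-6-Lab-hexa-2,4-dienoate | C=C1CC[C@H]2[C@](C)(C(=O)OC)CCC[C@]2(C)[C@H]1C/C=C(\C)/C=C/C(=O)OCC
F3 | step 8 | (2E,4E)-4-methyl-6-Lab-hexa-2,4-dien-1-ol | C=C1CC[C@H]2[C@](C)(C(=O)OC)CCC[C@]2(C)[C@H]1C/C=C(\C)/C=C/CO
F4 | step 8 | (2E,4E)-4-methyl-6-Lab-hexa-2,4-dienyl 3-Lab-propanoate | C=C1CC[C@H]2[C@](C)(C(=O)OC)CCC[C@]2(C)[C@H]1C/C=C(\C)/C=C/COC(=O)CC[C@H]1C(=C)CC[C@H]2[C@](C)(C(=O)OC)CCC[C@]12C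
F5 | step 8 | (2S,3S,4E)-3-ethenyl-4-methyl-6-Lab-2-(Lab-methyl)hex-4-enoic acid | C=C1CC[C@H]2[C@](C)(C(=O)OC)CCC[C@]2(C)[C@H]1C/C=C(\C)[C@@H](C=C)[C@@H](C(=O)O)C[C@H]1C(=C)CC[C@H]2[C@](C)(C(=O)OC)CCC[C@]12C
F6 | step 11 | (3S,4S,5E)-4-(2-hydroxyethyl)-5-methyl-7-Lab-3-(Lab-methyl)hept-5-en-2-one | C=C1CC[C@H]2[C@](C)(C(=O)OC)CCC[C@]2(C)[C@H]1C/C=C(\C)[C@@H](CCO)[C@@H](C(C)=O)C[C@H]1C(=C)CC[C@H]2[C@](C)(C(=O)OC)CCC[C@]12C
F7 | step 11 | (3S,4S)-4-acetyl-5-Lab-3-[(2E)-4-Lab-but-2-en-2-yl]pentanal | C=C1CC[C@H]2[C@](C)(C(=O)OC)CCC[C@]2(C)[C@H]1C/C=C(\C)[C@@H](CC=O)[C@@H](C(C)=O)C[C@H]1C(=C)CC[C@H]2[C@](C)(C(=O)OC)CCC[C@]12C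
F8 | step 11 | methyl enol ether of the homologated aldehyde (E/Z mixture) | C=C1CC[C@H]2[C@](C)(C(=O)OC)CCC[C@]2(C)[C@H]1C/C=C(\C)[C@@H](CC=COC)[C@@H](C(C)=O)C[C@H]1C(=C)CC[C@H]2[C@](C)(C(=O)OC)CCC[C@]12C
F9 | step 12 | diene with isopropenyl on C12 and but-3-enyl on C14′ | C=C1CC[C@H]2[C@](C)(C(=O)OC)CCC[C@]2(C)[C@H]1C/C=C(\C)[C@@H](CCC=C)[C@@H](C(C)=C)C[C@H]1C(=C)CC[C@H]2[C@](C)(C(=O)OC)CCC[C@]12C
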